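**Retrosynthetic overview**

1. Numbering used throughout (cembrane type): ring A = the 14-membered carbocycle C1–C14, with C3 = CH–O, C4 = C(OH)CH3 (methyl C18), C7 = CH–OOH, C8 (=C19H2), oxirane C11/C12 (methyl C20 on C12); ring B = the δ-lactone C1–C2–C3–O–C16(=O)–C15 (methyl C17 on C15).
2. Last disconnection: C7–OOH/C8=C19 goes back to the (7E)-C7=C8(C19H3) alkene of the macrocyclic lactone (singlet-oxygen ene reaction).
3. Key disconnection: C3–C4 and, in the same operation, O–C16. A samarium diiodide pinacol coupling of an acyclic C3 aldehyde/C4 methyl ketone that carries a C16 thioester closes ring A, then ring B, and sets C3 and C4.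
4. Enabling feature: C3/C4 is a vicinal secondary/tertiary diol junction (two carbonyl carbons in disguise), and the C3 oxygen is the ring oxygen of ring B, so a C16 acyl donor placed 1,5 to the aldehyde traps the new C3 alkoxide.
5. The acyclic precursor comes from (E)-geranylacetone (C4–C13, C18–C20): allylic oxidation, Sharpless epoxidation (oxirane, the first ring; C11, C12), allyl coupling and cross-metathesis (C14, C1–C3), then an organocatalytic Mukaiyama–Michael addition of a thiopropionate ketene acetal (C15–C17; sets C1 and C15).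

Key step: step 10

Remark: (E)-geranylacetone is assumed to be used as the isomerically pure commercial E isomer; all stereochemical outcomes below are predictions, not measured results.

**Route**

Step 1
Reactants: 1 (E)-geranylacetone, (5E)-6,10-dimethylundeca-5,9-dien-2-one
Product: 2 (5E,9E)-11-hydroxy-6,10-dimethylundeca-5,9-dien-2-one
Conditions: SeO2 (0.3 equiv), t-BuOOH (anhydrous, 2 equiv), CH2Cl2, 0 °C → rt; stopped before full conversion, 1 recycled
Reagents that add atoms: tert-butyl hydroperoxide, CC(C)(C)OO
Why: Selenium dioxide allylic oxidation (ene reaction, then [2,3]-sigmatropic shift, t-BuOOH as terminal oxidant) attacks the (E)-methyl group of the terminal trisubstituted alkene of geranyl-type chains in preference to the internal alkene and leaves the ketone alone; no stereocentre is formed and the 9E geometry follows from the [2,3] shift.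

Step 2
Reactants: 2 (5E,9E)-11-hydroxy-6,10-dimethylundeca-5,9-dien-2-one
Product: 3 (2E,6E)-10,10-dimethoxy-2,6-dimethylundeca-2,6-dien-1-ol
Conditions: HC(OMe)3, MeOH, PPTS (cat.), rt; then Et3N
Reagents that add atoms: trimethyl orthoformate, COC(OC)OC
Why: Acid-catalysed ketalization driven by the orthoformate masks the ketone against the Grignard reagent of step 4 as a dimethyl ketal, chosen because it can later be hydrolysed by acid too weak to open the epoxide; no stereocentre is formed.

Step 3
Reactants: 3 (2E,6E)-10,10-dimethoxy-2,6-dimethylundeca-2,6-dien-1-ol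
Product: 4 [(2S,3S)-3-[(3E)-7,7-dimethoxy-3-methyloct-3-en-1-yl]-2-methyloxiran-2-yl]methanol
Conditions: Ti(OiPr)4 (10 mol%), L-(+)-diethyl tartrate (12 mol%), t-BuOOH (anhydrous), 4 Å molecular sieves, CH2Cl2, −20 °C
Reagents that add atoms: tert-butyl hydroperoxide, CC(C)(C)OO
Why: Sharpless asymmetric epoxidation is directed by the allylic hydroxyl, so only the C11=C12 alkene reacts, and the L-(+)-tartrate ligand should deliver oxygen to the face that gives the (2S,3S)-epoxy alcohol, i.e. 11S and 12S.

Step 4
Reactants: 4 [(2S,3S)-3-[(3E)-7,7-dimethoxy-3-methyloct-3-en-1-yl]-2-methyloxiran-2-yl]methanol; 5 allylmagnesium bromide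
Product: 8 (2S,3S)-2-(but-3-en-1-yl)-3-[(3E)-7,7-dimethoxy-3-methyloct-3-en-1-yl]-2-methyloxirane, via lithium alkoxide 6 (not isolated), via epoxy triflate 7 (not isolated)
Conditions: n-BuLi, Et2O, −78 °C; Tf2O, −78 °C; then 5, CuBr·SMe2 (10 mol%), −78 → −30 °C
Reagents that add atoms: none
Why: A primary 2,3-epoxy triflate is displaced by a Grignard reagent under copper catalysis (SN2 at C13) much faster than the hindered trisubstituted epoxide is opened at low temperature, so the allyl group (C14, C1 and a sacrificial CH2) is attached with the oxirane stereocentres untouched.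

Step 5
Reactants: 8 (2S,3S)-2-(but-3-en-1-yl)-3-[(3E)-7,7-dimethoxy-3-methyloct-3-en-1-yl]-2-methyloxirane
Product: 9 (5E)-8-[(2S,3S)-3-(but-3-en-1-yl)-3-methyloxiran-2-yl]-6-methyloct-5-en-2-one
Conditions: PPTS (5 mol%), acetone/H2O (20:1), 0 °C → rt, stopped at full conversion
Reagents that add atoms: water, O
Why: Acid-catalysed hydrolysis of an acyclic dimethyl ketal is much faster than acid opening of a trisubstituted epoxide, so brief exposure to the weak pyridinium acid should release the C4 ketone alone; no stereocentre is affected.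

Step 6
Reactants: 9 (5E)-8-[(2S,3S)-3-(but-3-en-1-yl)-3-methyloxiran-2-yl]-6-methyloct-5-en-2-one; 10 (E)-crotonaldehyde
Product: 11 (2E)-5-[(2S,3S)-2-methyl-3-[(3E)-3-methyl-7-oxooct-3-en-1-yl]oxiran-2-yl]pent-2-enal
Conditions: 10 (5 equiv), Hoveyda–Grubbs second-generation catalyst [RuCl2(H2IMes)(=CH-C6H4-2-OiPr)] (5 mol%), CH2Cl2, 40 °C
Reagents that add atoms: none
Why: Olefin cross-metathesis of a terminal alkene with an enal partner is selective for the E enal, and the trisubstituted C7=C8 alkene, the epoxide and the ketone are inert to the ruthenium carbene.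

Step 7
Reactants: 12 propanoyl chloride; 13 propane-2-thiol
Product: 14 S-propan-2-yl propanethioate
Conditions: pyridine, CH2Cl2, 0 °C → rt
Reagents that add atoms: none
Why: Acylation of the thiol by the acid chloride with pyridine as base gives the thioester directly; no stereocentre is formed.

Step 8
Reactants: 14 S-propan-2-yl propanethioate
Product: 16 (Z)-trimethyl{[1-(propan-2-ylsulfanyl)prop-1-en-1-yl]oxy}silane (methyl cis to sulfur), via lithium thioester enolate 15 (not isolated)
Conditions: LiN(iPr)2, THF, −78 °C; Me3SiCl, −78 °C → rt; distillation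
Reagents that add atoms: chlorotrimethylsilane, C[Si](C)(C)Cl
Why: Kinetic deprotonation of the thioester by the lithium amide through a closed six-membered transition state places the methyl group trans to O–Li, and O-silylation fixes this geometry as the (Z)-ketene thioacetal.

Step 9
Reactants: 11 (2E)-5-[(2S,3S)-2-methyl-3-[(3E)-3-methyl-7-oxooct-3-en-1-yl]oxiran-2-yl]pent-2-enal; 16 (Z)-trimethyl{[1-(propan-2-ylsulfanyl)prop-1-en-1-yl]oxy}silane
Product: 17 S-propan-2-yl (2S,3R)-2-methyl-5-[(2S,3S)-2-methyl-3-[(3E)-3-methyl-7-oxooct-3-en-1-yl]oxiran-2-yl]-3-(2-oxoethyl)pentanethioate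
Conditions: 16 (2.5 equiv), (2S,5S)-5-benzyl-2-tert-butyl-3-methylimidazolidin-4-one·CF3CO2H (20 mol%), CH2Cl2, H2O (2 equiv), −55 °C
Reagents that add atoms: none
Why: Iminium-ion organocatalysis (Mukaiyama–Michael addition of a thioester ketene acetal to an (E)-β-alkyl enal) should add the nucleophile to the Re face of C1 left open by the benzyl group of the (2S,5S) catalyst (1R), while the open transition state with the (Z)-ketene thioacetal should give the 2,3-syn relationship (15S); the remote ketone and epoxide are spectators at −55 °C.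

Step 10
Reactants: 17 S-propan-2-yl (2S,3R)-2-methyl-5-[(2S,3S)-2-methyl-3-[(3E)-3-methyl-7-oxooct-3-en-1-yl]oxiran-2-yl]-3-(2-oxoethyl)pentanethioate
Product: 19 (1R,3R,4S,7E,11S,12S,15S)-11,12-epoxy-4-hydroxycembr-7-en-16,3-olide (rings A and B closed), via macrocyclic diol thioester 18 (not isolated)
Conditions: SmI2 (3 equiv, 0.1 M in THF), THF, syringe-pump addition of 17 (final 2 mM), −20 °C → rt; aq. NH4Cl
Reagents that add atoms: none
Why: Electron transfer from divalent samarium to the more easily reduced aldehyde gives a trivalent-samarium ketyl at C3 that adds to the samarium-bound C4 ketone (C3–C4 bond), a second electron transfer gives the 3,4-diolate 18, and the C3 alkoxide then acylates itself on the C16 thioester with loss of thiolate. The closest known reaction type is the low-valent-metal pinacol macrocyclization of keto aldehydes used for 14-membered cembranoid 3,4-diols, joined to the familiar lactonization of samarium alkoxides onto a neighbouring acyl group. Ring A closes by 14-exo-trig attack of the ketyl carbon on the ketone, and ring B by 6-exo-trig acyl substitution. C3 (R) requires bond formation on the Si face of the aldehyde and is expected to be controlled by C1: samarium can bridge the ketyl oxygen and the C16 thioester carbonyl in a lactone-like chelate in which C14 (on C1) and C17 (on C15) are equatorial, so that C4 enters cis to C14. C4 (S) requires the Re face of the ketone and is expected to be controlled by binding of both oxygens to one samarium (syn-oxygen topology), with C2 and C5, both members of the ring being closed, on one side of the five-membered chelate and H and C18 on the other. The step needs this one erythro (3R,4S) isomer out of four, reduction of the aldehyde before the ketone, and ring closure over dimerization; these should be secured by the three-point chelation that the 1,5-aldehyde/thioester pattern allows (no hexamethylphosphoramide, which would break it), by the reduction-potential gap between aldehyde and ketone, by the (E)-alkene and trans-epoxide that stiffen the ten-atom tether, and by slow addition at high dilution.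

Step 11
Reactants: 19 (1R,3R,4S,7E,11S,12S,15S)-11,12-epoxy-4-hydroxycembr-7-en-16,3-olide
Product: 20 (1R,3R,4S,7S,11S,12S,15S)-11,12-epoxy-7-hydroperoxy-4-hydroxycembr-8(19)-en-16,3-olide
Conditions: O2, 5,10,15,20-tetraphenylporphyrin (1 mol%), visible light, CH2Cl2, 0 °C; stopped at partial conversion
Reagents that add atoms: dioxygen, O=O
Why: Schenck ene reaction: singlet oxygen adds to C7 of the only remaining trisubstituted alkene with hydrogen abstraction from the C19 methyl, which lies on the disubstituted side of the alkene together with C6 (cis effect) and is always stereoelectronically aligned, giving the C7 hydroperoxide and the C8=C19 methylene; 7S requires oxygen delivery to the Si face of C7, taken to be the exposed outer face of the alkene in the lactone-bridged macrocycle.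

**Compound list**

1 | (E)-geranylacetone, (5E)-6,10-dimethylundeca-5,9-dien-2-one | CC(=O)CC/C=C(\C)CCC=C(C)C | starting material
2 | (5E,9E)-11-hydroxy-6,10-dimethylundeca-5,9-dien-2-one | CC(=O)CC/C=C(\C)CC/C=C(\C)CO | intermediate
3 | (2E,6E)-10,10-dimethoxy-2,6-dimethylundeca-2,6-dien-1-ol | COC(C)(OC)CC/C=C(\C)CC/C=C(\C)CO | intermediate
4 | [(2S,3S)-3-[(3E)-7,7-dimethoxy-3-methyloct-3-en-1-yl]-2-methyloxiran-2-yl]methanol | COC(C)(OC)CC/C=C(\C)CC[C@@H]1O[C@@]1(C)CO | intermediate
5 | allylmagnesium bromide | C=CC[Mg]Br | starting material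
6 | lithium alkoxide of 4 (formed in the flask) | COC(C)(OC)CC/C=C(\C)CC[C@@H]1O[C@@]1(C)C[O-].[Li+] | intermediate
7 | trifluoromethanesulfonate of 4 (epoxy triflate, formed in the flask) | COC(C)(OC)CC/C=C(\C)CC[C@@H]1O[C@@]1(C)COS(=O)(=O)C(F)(F)F | intermediate
8 | (2S,3S)-2-(but-3-en-1-yl)-3-[(3E)-7,7-dimethoxy-3-methyloct-3-en-1-yl]-2-methyloxirane | COC(C)(OC)CC/C=C(\C)CC[C@@H]1O[C@@]1(C)CCC=C | intermediate
9 | (5E)-8-[(2S,3S)-3-(but-3-en-1-yl)-3-methyloxiran-2-yl]-6-methyloct-5-en-2-one | CC(=O)CC/C=C(\C)CC[C@@H]1O[C@@]1(C)CCC=C | intermediate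
10 | (E)-crotonaldehyde, (2E)-but-2-enal | C/C=C/C=O | starting material
11 | (2E)-5-[(2S,3S)-2-methyl-3-[(3E)-3-methyl-7-oxooct-3-en-1-yl]oxiran-2-yl]pent-2-enal | CC(=O)CC/C=C(\C)CC[C@@H]1O[C@@]1(C)CC/C=C/C=O | intermediate
12 | propanoyl chloride | CCC(=O)Cl | starting material
13 | propane-2-thiol | CC(C)S | starting material
14 | S-propan-2-yl propanethioate | CCC(=O)SC(C)C | intermediate
15 | lithium (Z)-1-(propan-2-ylsulfanyl)prop-1-en-1-olate (methyl cis to S, formed in the flask) | C/C=C(\SC(C)C)[O-].[Li+] | intermediate
16 | (Z)-trimethyl{[1-(propan-2-ylsulfanyl)prop-1-en-1-yl]oxy}silane | C/C=C(\SC(C)C)O[Si](C)(C)C | intermediate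
17 | S-propan-2-yl (2S,3R)-2-methyl-5-[(2S,3S)-2-methyl-3-[(3E)-3-methyl-7-oxooct-3-en-1-yl]oxiran-2-yl]-3-(2-oxoethyl)pentanethioate | CC(=O)CC/C=C(\C)CC[C@@H]1O[C@@]1(C)CC[C@H](CC=O)[C@H](C)C(=O)SC(C)C | intermediate
18 | S-propan-2-yl (2S)-2-[(1R,3R,4S,7E,11S,12S)-11,12-epoxy-3,4-dihydroxy-4,8,12-trimethylcyclotetradec-7-en-1-yl]propanethioate (present in the flask as its samarium diolate) | C1C/C=C(\C)CC[C@@H]2O[C@@]2(C)CC[C@@H]([C@H](C)C(=O)SC(C)C)C[C@@H](O)[C@@]1(C)O | intermediate
19 | (1R,3R,4S,7E,11S,12S,15S)-11,12-epoxy-4-hydroxycembr-7-en-16,3-olide | C1C/C=C(\C)CC[C@@H]2O[C@@]2(C)CC[C@@H]2C[C@@H](OC(=O)[C@H]2C)[C@@]1(C)O | intermediate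
20 | (1R,3R,4S,7S,11S,12S,15S)-11,12-epoxy-7-hydroperoxy-4-hydroxycembr-8(19)-en-16,3-olide | C=C1CC[C@@H]2O[C@@]2(C)CC[C@@H]2C[C@@H](OC(=O)[C@H]2C)[C@@](C)(O)CC[C@@H]1OO | target

**Step count and risks**

Total step count: 11. Longest linear sequence: 9 steps (steps 1–6, 9, 10, 11).

Steps most likely to fail:

1. Step 10. What may go wrong: the ketyl and the ketone may meet with the wrong facial topicity at C3 (threo in place of erythro diol series), and intermolecular coupling may compete if dilution is insufficient. The four-isomer outcome is the least predictable point of the route. Fallback (sets out from 17, returns at 18): the coupling is run at −78 °C and quenched cold, before ring B closes, so that the diol thioesters are isolated. The 3-epimeric diol thioester F1 (alone or mixed with 18) is oxidized at its secondary C3 hydroxyl (SO3·pyridine, DMSO, i-Pr2NEt, Parikh–Doering oxidation) to the α-hydroxy ketone F2. Zn(BH4)2 in Et2O at −20 °C then reduces the C3 ketone through the zinc chelate with the C4 hydroxyl, hydride entering from the chelate face that carries the C18 methyl, which should give the erythro diol thioester 18; a trace of DBU closes ring B to 19. C3 is thereby set from C4 by 1,2-chelation control instead of in the carbon–carbon bond formation, so four possible isomers collapse to two; an error at C4 is not repaired.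

2. Step 11. What may go wrong: oxygen transfer to the wrong face of C7, and competing hydrogen abstraction from C6 leading to the tertiary C8 hydroperoxide. Fallback (sets out from 19, returns at 20): if the 7R hydroperoxide F3 is the main ene product, it is reduced with PPh3 to the 7R allylic alcohol F4, converted with MsCl/Et3N (CH2Cl2, −40 °C; the tertiary C4 hydroxyl does not react) into the 7R mesylate F5, and displaced with anhydrous H2O2 in Et2O at low temperature (SN2, inversion) to give 20. The wrong regioisomer is not repaired by this sequence.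

3. Step 9. What may go wrong: erosion of the syn/anti diastereoselectivity in the open transition state, giving the C15 epimer. Fallback (sets out from 11, returns at 19): the anti adduct F6 is taken through the samarium diiodide step unchanged (by way of the 15-epimeric diol thioester F7, not isolated) to the 15-epimeric lactone F8. F8 is equilibrated with DBU (toluene, 60 °C) at the enolizable C15 to 19, in which C17, C14 and C4 are all equatorial on the lactone chair; C15 is then set under thermodynamic instead of kinetic control. A loss of enantiocontrol at C1 is not repaired by this.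

**Further compounds**

F1 | step 10 | S-propan-2-yl (2S)-2-[(1R,3S,4S,7E,11S,12S)-11,12-epoxy-3,4-dihydroxy-4,8,12-trimethylcyclotetradec-7-en-1-yl]propanethioate (3-epimer of 18) | C1C/C=C(\C)CC[C@@H]2O[C@@]2(C)CC[C@@H]([C@H](C)C(=O)SC(C)C)C[C@H](O)[C@@]1(C)O
F2 | step 10 | S-propan-2-yl (2S)-2-[(1R,4S,7E,11S,12S)-11,12-epoxy-4-hydroxy-4,8,12-trimethyl-3-oxocyclotetradec-7-en-1-yl]propanethioate | C1C/C=C(\C)CC[C@@H]2O[C@@]2(C)CC[C@@H]([C@H](C)C(=O)SC(C)C)CC(=O)[C@@]1(C)O
F3 | step 11 | (1R,3R,4S,7R,11S,12S,15S)-11,12-epoxy-7-hydroperoxy-4-hydroxycembr-8(19)-en-16,3-olide (7-epimer of 20) | C=C1CC[C@@H]2O[C@@]2(C)CC[C@@H]2C[C@@H](OC(=O)[C@H]2C)[C@@](C)(O)CC[C@H]1OO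
F4 | step 11 | (1R,3R,4S,7R,11S,12S,15S)-11,12-epoxy-4,7-dihydroxycembr-8(19)-en-16,3-olide | C=C1CC[C@@H]2O[C@@]2(C)CC[C@@H]2C[C@@H](OC(=O)[C@H]2C)[C@@](C)(O)CC[C@H]1O
F5 | step 11 | 7-O-methanesulfonate of the (7R) allylic alcohol F4 | C=C1CC[C@@H]2O[C@@]2(C)CC[C@@H]2C[C@@H](OC(=O)[C@H]2C)[C@@](C)(O)CC[C@H]1OS(C)(=O)=O
F6 | step 9 | S-propan-2-yl (2R,3R)-2-methyl-5-[(2S,3S)-2-methyl-3-[(3E)-3-methyl-7-oxooct-3-en-1-yl]oxiran-2-yl]-3-(2-oxoethyl)pentanethioate (C15 epimer of 17) | CC(=O)CC/C=C(\C)CC[C@@H]1O[C@@]1(C)CC[C@H](CC=O)[C@@H](C)C(=O)SC(C)C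
F7 | step 9 | S-propan-2-yl (2R)-2-[(1R,3R,4S,7E,11S,12S)-11,12-epoxy-3,4-dihydroxy-4,8,12-trimethylcyclotetradec-7-en-1-yl]propanethioate (C15 epimer of 18) | C1C/C=C(\C)CC[C@@H]2O[C@@]2(C)CC[C@@H]([C@@H](C)C(=O)SC(C)C)C[C@@H](O)[C@@]1(C)O
F8 | step 9 | (1R,3R,4S,7E,11S,12S,15R)-11,12-epoxy-4-hydroxycembr-7-en-16,3-olide (C15 epimer of 19) | C1C/C=C(\C)CC[C@@H]2O[C@@]2(C)CC[C@@H]2C[C@@H](OC(=O)[C@@H]2C)[C@@]1(C)O
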